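**Plan**

- In the retrosynthesis the two O–Si bonds at O5 and O7 are cut first. Then both bonds to the C4 carbonyl carbon (C3–C4 and C4–C4a) are cut together, so that C4 leaves as carbon monoxide and ring C opens to a Z enol triflate.
- This works because C4 of ring C lies between the vinyl carbon C3 of the O1–C2=C3 enol ether and C4a of ring A. Ring A is a phloroglucinol-type ring whose two carbons ortho to O1 are equivalent and strongly nucleophilic.
- The triflate goes back to an α-aryloxy ketone, which is cut at C3–C1' (ring B aryllithium plus Weinreb amide) and at O1–C2 (ring A phenol plus bromoacetamide).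
- Forward: the ring A and ring B pieces are made separately from phloroglucinol and 2,5-dimethoxyphenol and joined through the two-carbon unit C2–C3. Ring C is closed last around CO, and desilylation ends the route.
- The target has no stereocentre. The only stereochemical element of the route, the Z geometry of the enol triflate, comes from a potassium-chelated Z enolate.

Key step: step 7

Assumption: the four starting materials are taken as purchasable, and the acylpalladium intermediate of the key step is drawn without its phosphine ligands.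

**Step 1**
Reactants: 1 phloroglucinol
Product: 2 3,5-bis(triisopropylsilyloxy)phenol
Conditions: TIPSCl (2.0 equiv), imidazole, DMF, 0 °C to rt; chromatography
Reagents that add atoms: chlorotriisopropylsilane, CC(C)[Si](Cl)(C(C)C)C(C)C
Why: Silyl ether formation on a triphenol with three equivalent hydroxyls should give the bis-ether as the main product of a statistical silylation, the mono- and tris-ethers being separable and recyclable.

**Step 2**
Reactants: 2 3,5-bis(triisopropylsilyloxy)phenol; 3 2-bromo-N-methoxy-N-methylacetamide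
Product: 4 2-[3,5-bis(triisopropylsilyloxy)phenoxy]-N-methoxy-N-methylacetamide
Conditions: K2CO3, acetone, rt
Reagents that add atoms: none
Why: Williamson ether synthesis, in which the phenoxide displaces bromide from the activated α-bromo amide under a weak base that the bulky aryl silyl ethers should tolerate.

**Step 3**
Reactants: 5 2,5-dimethoxyphenol
Product: 6 4-bromo-2,5-dimethoxyphenol
Conditions: NBS (1.0 equiv), MeCN, 0 °C
Reagents that add atoms: N-bromosuccinimide, O=C1CCC(=O)N1Br
Why: Electrophilic aromatic bromination should go to the carbon para to the free hydroxyl and ortho to the 5-methoxy group, the most activated and least hindered position.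

**Step 4**
Reactants: 6 4-bromo-2,5-dimethoxyphenol; 7 1-bromo-3-methylbut-2-ene (prenyl bromide)
Product: 8 1-bromo-2,5-dimethoxy-4-(3-methylbut-2-enyloxy)benzene
Conditions: K2CO3, acetone, 50 °C
Reagents that add atoms: none
Why: Williamson ether synthesis by SN2 attack of the phenoxide at the primary allylic carbon, with O-alkylation favoured under carbonate in acetone.

**Step 5**
Reactants: 8 1-bromo-2,5-dimethoxy-4-(3-methylbut-2-enyloxy)benzene; 4 2-[3,5-bis(triisopropylsilyloxy)phenoxy]-N-methoxy-N-methylacetamide
Product: 11 2-[3,5-bis(triisopropylsilyloxy)phenoxy]-1-[2,5-dimethoxy-4-(3-methylbut-2-enyloxy)phenyl]ethanone, via aryllithium 9 (not isolated), via lithium hemiaminal adduct 10 (not isolated)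
Conditions: n-BuLi, THF, −78 °C; then 4, −78 to 0 °C; aq. NH4Cl
Reagents that add atoms: none
Why: Bromine–lithium exchange followed by a Weinreb ketone synthesis, in which the chelated tetrahedral adduct 10 holds until work-up and so prevents over-addition.

**Step 6**
Reactants: 11 2-[3,5-bis(triisopropylsilyloxy)phenoxy]-1-[2,5-dimethoxy-4-(3-methylbut-2-enyloxy)phenyl]ethanone
Product: 13 (Z)-2-[3,5-bis(triisopropylsilyloxy)phenoxy]-1-[2,5-dimethoxy-4-(3-methylbut-2-enyloxy)phenyl]ethenyl trifluoromethanesulfonate, via potassium enolate 12 (not isolated)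
Conditions: KN(SiMe3)2, THF, −78 °C; then PhNTf2, −78 to 0 °C
Reagents that add atoms: N-phenylbis(trifluoromethanesulfonimide), O=S(=O)(N(c1ccccc1)S(=O)(=O)C(F)(F)F)C(F)(F)F
Why: Enol triflate formation, in which deprotonation should give the Z enolate (potassium bridging the enolate and aryloxy oxygens, ring B trans to the aryloxy group) and O-sulfonylation keeps that geometry.

**Step 7**
Reactants: 13 (Z)-2-[3,5-bis(triisopropylsilyloxy)phenoxy]-1-[2,5-dimethoxy-4-(3-methylbut-2-enyloxy)phenyl]ethenyl trifluoromethanesulfonate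
Product: 15 3-[2,5-dimethoxy-4-(3-methylbut-2-enyloxy)phenyl]-5,7-bis(triisopropylsilyloxy)chromen-4-one, via acylpalladium triflate 14 (not isolated)
Conditions: Pd(OAc)2 (10 mol %), PCy3 (20 mol %), CsOPiv (2 equiv), CO (1 atm), PhMe, 100 °C
Reagents that add atoms: carbon monoxide, [C-]#[O+]
Why: Proposed new method: Zerovalent palladium, formed in the flask from Pd(OAc)2 and PCy3, should insert into the vinyl C–OTf bond of 13 with retention of geometry, and CO should then insert into the vinyl–palladium bond to give the acylpalladium triflate 14 (new C3–C4 bond). The divalent palladium acyl group then acylates the ring A carbon ortho to the ether oxygen (new C4–C4a bond), either through pivalate-assisted concerted metalation–deprotonation to a seven-membered palladacycle and C–C reductive elimination or through Friedel–Crafts-type attack of the electron-rich ring on the acyl complex, while CsOPiv takes up the triflic acid. The closest known reaction type is the palladium-catalysed cyclocarbonylation of ortho-halobiaryls to fluorenones and the carbonylative cyclisation of diaryl ethers to xanthones; new here are the enol triflate as electrophile and the aryl vinyl ether as tether. Ring C closes in the 6-exo-trig mode, C4a attacking the acyl carbon at the end of the chain C8a–O1–C2=C3–C4, and no stereocentre is formed. The step needs the acyl group and the aryloxy ring on the same side of the C2=C3 double bond, which the Z geometry of 13 secures, and it needs no regiochemical choice, because the two carbons ortho to the ether oxygen of the 3,5-disilyloxyphenoxy ring are equivalent. It also needs CO insertion to outrun direct C–H vinylation to a 3-arylbenzofuran, which the CO atmosphere and the fast insertion into a vinyl–palladium bond should ensure, and it needs conditions free of strong acid or base, which the prenyl ether and the silyl ethers should survive.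

**Step 8**
Reactants: 15 3-[2,5-dimethoxy-4-(3-methylbut-2-enyloxy)phenyl]-5,7-bis(triisopropylsilyloxy)chromen-4-one
Product: 16 brandisianin A
Conditions: Bu4NF, AcOH, THF, 0 °C
Reagents that add atoms: none
Why: Fluoride-mediated cleavage of the two aryl silyl ethers, buffered with acetic acid so that the base-sensitive pyranone ring and the prenyl ether should stay intact.

**Compound list**

1 | phloroglucinol (benzene-1,3,5-triol) | Oc1cc(O)cc(O)c1 | starting material
2 | 3,5-bis(triisopropylsilyloxy)phenol | Oc1cc(O[Si](C(C)C)(C(C)C)C(C)C)cc(O[Si](C(C)C)(C(C)C)C(C)C)c1 | intermediate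
3 | 2-bromo-N-methoxy-N-methylacetamide | CON(C)C(=O)CBr | starting material
4 | 2-[3,5-bis(triisopropylsilyloxy)phenoxy]-N-methoxy-N-methylacetamide | CON(C)C(=O)COc1cc(O[Si](C(C)C)(C(C)C)C(C)C)cc(O[Si](C(C)C)(C(C)C)C(C)C)c1 | intermediate
5 | 2,5-dimethoxyphenol | COc1ccc(OC)c(O)c1 | starting material
6 | 4-bromo-2,5-dimethoxyphenol | COc1cc(Br)c(OC)cc1O | intermediate
7 | 1-bromo-3-methylbut-2-ene (prenyl bromide) | CC(C)=CCBr | starting material
8 | 1-bromo-2,5-dimethoxy-4-(3-methylbut-2-enyloxy)benzene | COc1cc(Br)c(OC)cc1OCC=C(C)C | intermediate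
9 | [2,5-dimethoxy-4-(3-methylbut-2-enyloxy)phenyl]lithium (not isolated) | [Li]c1cc(OC)c(OCC=C(C)C)cc1OC | intermediate
10 | lithium 2-[3,5-bis(triisopropylsilyloxy)phenoxy]-1-[2,5-dimethoxy-4-(3-methylbut-2-enyloxy)phenyl]-1-[methoxy(methyl)amino]ethanolate, racemic (not isolated) | [Li]OC(COc1cc(O[Si](C(C)C)(C(C)C)C(C)C)cc(O[Si](C(C)C)(C(C)C)C(C)C)c1)(N(C)OC)c1cc(OC)c(OCC=C(C)C)cc1OC | intermediate
11 | 2-[3,5-bis(triisopropylsilyloxy)phenoxy]-1-[2,5-dimethoxy-4-(3-methylbut-2-enyloxy)phenyl]ethanone | O=C(COc1cc(O[Si](C(C)C)(C(C)C)C(C)C)cc(O[Si](C(C)C)(C(C)C)C(C)C)c1)c1cc(OC)c(OCC=C(C)C)cc1OC | intermediate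
12 | potassium (Z)-2-[3,5-bis(triisopropylsilyloxy)phenoxy]-1-[2,5-dimethoxy-4-(3-methylbut-2-enyloxy)phenyl]ethenolate (not isolated) | [K]O/C(=C\Oc1cc(O[Si](C(C)C)(C(C)C)C(C)C)cc(O[Si](C(C)C)(C(C)C)C(C)C)c1)c1cc(OC)c(OCC=C(C)C)cc1OC | intermediate
13 | (Z)-2-[3,5-bis(triisopropylsilyloxy)phenoxy]-1-[2,5-dimethoxy-4-(3-methylbut-2-enyloxy)phenyl]ethenyl trifluoromethanesulfonate | FC(F)(F)S(=O)(=O)O/C(=C\Oc1cc(O[Si](C(C)C)(C(C)C)C(C)C)cc(O[Si](C(C)C)(C(C)C)C(C)C)c1)c1cc(OC)c(OCC=C(C)C)cc1OC | intermediate
14 | [(Z)-3-[3,5-bis(triisopropylsilyloxy)phenoxy]-2-[2,5-dimethoxy-4-(3-methylbut-2-enyloxy)phenyl]prop-2-enoyl]palladium trifluoromethanesulfonate, phosphine ligands not drawn (not isolated) | O=C([Pd]OS(=O)(=O)C(F)(F)F)/C(=C\Oc1cc(O[Si](C(C)C)(C(C)C)C(C)C)cc(O[Si](C(C)C)(C(C)C)C(C)C)c1)c1cc(OC)c(OCC=C(C)C)cc1OC | intermediate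
15 | 3-[2,5-dimethoxy-4-(3-methylbut-2-enyloxy)phenyl]-5,7-bis(triisopropylsilyloxy)chromen-4-one | COc1cc(-c2coc3cc(O[Si](C(C)C)(C(C)C)C(C)C)cc(O[Si](C(C)C)(C(C)C)C(C)C)c3c2=O)c(OC)cc1OCC=C(C)C | intermediate
16 | brandisianin A, 5,7-dihydroxy-3-[2,5-dimethoxy-4-(3-methylbut-2-enyloxy)phenyl]chromen-4-one | COc1cc(-c2coc3cc(O)cc(O)c3c2=O)c(OC)cc1OCC=C(C)C | target

**Step count**

Total: 8 steps. Longest linear sequence: 6 steps (steps 1, 2, 5, 6, 7, 8 from phloroglucinol; equally steps 3, 4, 5, 6, 7, 8 from 2,5-dimethoxyphenol).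

**Steps most likely to fail**

Step 7. The acylpalladium intermediate may fail to reach the ring A C–H position, which is flanked by the ether oxygen and a bulky silyloxy group. It could then be lost to hydrolysis, to decarbonylation followed by direct vinylation, or to slow ionisation of the prenyl ether by zerovalent palladium. The fallback forms the same two bonds in separate, known operations, sets out from 13 and comes back at 15. Palladium-catalysed hydroxycarbonylation of the vinyl triflate (Pd(OAc)2, PPh3, Et3N, water, CO, DMF, 60 °C) should give (Z)-3-[3,5-bis(triisopropylsilyloxy)phenoxy]-2-[2,5-dimethoxy-4-(3-methylbut-2-enyloxy)phenyl]prop-2-enoic acid F1. Treatment with 1-chloro-N,N,2-trimethylprop-1-enylamine in CH2Cl2 at 0 °C should convert it under neutral conditions into the acid chloride F2. AgOTf with 2,6-di-tert-butyl-4-methylpyridine in CH2Cl2 at −40 °C should turn this into the acyl triflate F3, which is expected to close ring C at once by intramolecular Friedel–Crafts acylation of the phloroglucinol-type ring to give 15.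

Step 6. Enolisation may be incompletely Z-selective, and only the Z isomer can cyclise; the electron-rich enol triflate may also hydrolyse during purification. The fallback separates enolisation from sulfonylation, sets out from 11 and comes back at 13. Soft enolisation with Me3SiOTf and Et3N in CH2Cl2 at 0 °C should give the thermodynamically preferred (Z)-trimethylsilyl enol ether F4, which can be purified and its geometry checked. MeLi in THF at 0 °C should cleave it to the lithium (Z)-enolate F5, and PhNTf2 then gives 13.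

Step 5. The aryllithium may deprotonate the acidic α-aryloxy methylene of the Weinreb amide instead of adding to the carbonyl, or attack a silyl ether. The fallback reverses the order of bond formation so that the silyl ethers never meet an organolithium; it sets out from 8 and 2 and comes back at 11. The aryllithium 9, made from 8 as before, is added to 2-chloro-N-methoxy-N-methylacetamide at −78 °C and should give, through the lithium hemiaminal adduct F6, the α-chloro ketone 2-chloro-1-[2,5-dimethoxy-4-(3-methylbut-2-enyloxy)phenyl]ethanone F7. Alkylation of phenol 2 with this phenacyl chloride (K2CO3, catalytic KI, acetone, rt) then gives 11.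

**Further compounds**

F1 | step 7 | (Z)-3-[3,5-bis(triisopropylsilyloxy)phenoxy]-2-[2,5-dimethoxy-4-(3-methylbut-2-enyloxy)phenyl]prop-2-enoic acid | OC(=O)/C(=C\Oc1cc(O[Si](C(C)C)(C(C)C)C(C)C)cc(O[Si](C(C)C)(C(C)C)C(C)C)c1)c1cc(OC)c(OCC=C(C)C)cc1OC
F2 | step 7 | (Z)-3-[3,5-bis(triisopropylsilyloxy)phenoxy]-2-[2,5-dimethoxy-4-(3-methylbut-2-enyloxy)phenyl]prop-2-enoyl chloride | ClC(=O)/C(=C\Oc1cc(O[Si](C(C)C)(C(C)C)C(C)C)cc(O[Si](C(C)C)(C(C)C)C(C)C)c1)c1cc(OC)c(OCC=C(C)C)cc1OC
F3 | step 7 | (Z)-3-[3,5-bis(triisopropylsilyloxy)phenoxy]-2-[2,5-dimethoxy-4-(3-methylbut-2-enyloxy)phenyl]prop-2-enoyl trifluoromethanesulfonate | FC(F)(F)S(=O)(=O)OC(=O)/C(=C\Oc1cc(O[Si](C(C)C)(C(C)C)C(C)C)cc(O[Si](C(C)C)(C(C)C)C(C)C)c1)c1cc(OC)c(OCC=C(C)C)cc1OC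
F4 | step 6 | [(Z)-2-[3,5-bis(triisopropylsilyloxy)phenoxy]-1-[2,5-dimethoxy-4-(3-methylbut-2-enyloxy)phenyl]ethenoxy]trimethylsilane | C[Si](C)(C)O/C(=C\Oc1cc(O[Si](C(C)C)(C(C)C)C(C)C)cc(O[Si](C(C)C)(C(C)C)C(C)C)c1)c1cc(OC)c(OCC=C(C)C)cc1OC
F5 | step 6 | lithium (Z)-2-[3,5-bis(triisopropylsilyloxy)phenoxy]-1-[2,5-dimethoxy-4-(3-methylbut-2-enyloxy)phenyl]ethenolate | [Li]O/C(=C\Oc1cc(O[Si](C(C)C)(C(C)C)C(C)C)cc(O[Si](C(C)C)(C(C)C)C(C)C)c1)c1cc(OC)c(OCC=C(C)C)cc1OC
F6 | step 5 | lithium 2-chloro-1-[2,5-dimethoxy-4-(3-methylbut-2-enyloxy)phenyl]-1-[methoxy(methyl)amino]ethanolate, racemic | [Li]OC(CCl)(N(C)OC)c1cc(OC)c(OCC=C(C)C)cc1OC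
F7 | step 5 | 2-chloro-1-[2,5-dimethoxy-4-(3-methylbut-2-enyloxy)phenyl]ethanone | O=C(CCl)c1cc(OC)c(OCC=C(C)C)cc1OC
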